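**Retrosynthetic overview**

1. The target is two cis-3,4-dihydro-4-arylcoumarins joined C3–C3'. All four stereocentres are set last, by double syn hydrogenation of the flat 4,4'-diaryl-3,3'-bicoumarin 25; the half A aryl group enters by Suzuki coupling at C4.
2. Feature used: ring A (C4a, C5, C6, C7, C8, C8a of the 5,7-dihydroxy half) is a phloroglucinol whose C4a carries C4 and whose C8a oxygen is tied to C2. This is an acylphloroglucinol lactonised onto an ester, the Claisen-folded form of a 3,5,7-triketo ester.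
3. Key disconnection: C4a–C8a and O1–C2 of half A, back to the pyrone-masked triketo ester 17.
4. 17 comes from a decarboxylative Claisen union (C3–C4 of half A) of the half B malonic half ester 10 with pyronylacetic acid 13; half B comes from benzophenone 5 and methyl succinyl chloride 6.
5. Ring order: half B pyranone (step 5), then ring A and the half A pyranone together (step 11), then saturation of both pyranones (step 16).

Key step: step 11

Remark: coumarin numbering is used for each half (half A has the 5,7-oxygens, half B the 5,6,7,8-oxygens); CouB means the 5,6,7,8-tetramethoxy-4-(4-methoxyphenyl)-2-oxo-2H-chromen-3-yl group; the hindered C3–C3' axis of 20 to 25 is assumed to equilibrate at the temperatures used, so no axial descriptor is given.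

**Route**

Step 1
Reactants: 1 3,4,5-trimethoxyphenol; 2 4-methoxybenzoyl chloride
Product: 3 (2-hydroxy-4,5,6-trimethoxyphenyl)(4-methoxyphenyl)methanone
Conditions: AlCl3, Et2O, 0 °C to rt; aq. HCl
Reagents that add atoms: none
Why: Friedel–Crafts acylation at one of the two equivalent free positions of 1 (ortho to OH, para to a methoxy) should stop after one acylation because the product is held as a deactivated aluminium chelate.

Step 2
Reactants: 3 (2-hydroxy-4,5,6-trimethoxyphenyl)(4-methoxyphenyl)methanone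
Product: 4 (3-bromo-2-hydroxy-4,5,6-trimethoxyphenyl)(4-methoxyphenyl)methanone
Conditions: N-bromosuccinimide (1.0 equiv), MeCN, 0 °C
Reagents that add atoms: N-bromosuccinimide, O=C1CCC(=O)N1Br
Why: Electrophilic aromatic bromination should take the single remaining hydrogen of the phenol ring (ortho to OH, para to a methoxy), which is far more activated than the carbonyl-deactivated anisoyl ring.

Step 3
Reactants: 4 (3-bromo-2-hydroxy-4,5,6-trimethoxyphenyl)(4-methoxyphenyl)methanone
Product: 5 (2-hydroxy-3,4,5,6-tetramethoxyphenyl)(4-methoxyphenyl)methanone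
Conditions: NaOCH3 (5 equiv), CuBr (10 mol%), DMF/MeOH, 105 °C; aq. HCl
Reagents that add atoms: sodium methoxide, [Na+].[O-]C
Why: Copper-catalysed Ullmann-type methoxylation of an ortho-bromophenol (the reaction type that turns 5-bromovanillin into syringaldehyde) should replace Br by OCH3 and leave the non-enolisable diaryl ketone alone.

Step 4
Reactants: 5 (2-hydroxy-3,4,5,6-tetramethoxyphenyl)(4-methoxyphenyl)methanone; 6 methyl 4-chloro-4-oxobutanoate
Product: 7 methyl 2,3,4,5-tetramethoxy-6-(4-methoxybenzoyl)phenyl butanedioate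
Conditions: Et3N, DMAP (cat.), CH2Cl2, 0 °C to rt
Reagents that add atoms: none
Why: DMAP-catalysed O-acylation of the hindered, hydrogen-bonded phenol by the acid chloride should give the aryl ester, the methyl ester end being inert.

Step 5
Reactants: 7 methyl 2,3,4,5-tetramethoxy-6-(4-methoxybenzoyl)phenyl butanedioate
Product: 9 methyl 2-(CouB)acetate, via 2-(CouB)acetic acid 8 (not isolated)
Conditions: KN(SiMe3)2 (1.2 equiv), THF, −78 to 0 °C, dilute; then HCl in MeOH (excess), 50 °C
Reagents that add atoms: methanol, CO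
Why: In a Stobbe-type sequence the enolate alpha to the aryl ester should add to the diaryl ketone (6-ring aldol), the alkoxide lactonise onto the methyl ester and E1cB opening give the conjugated coumarin-3-acetate, which acidic methanol re-esterifies (Fischer esterification).

Step 6
Reactants: 9 methyl 2-(CouB)acetate
Product: 10 3-methoxy-3-oxo-2-(CouB)propanoic acid (racemic, used at once)
Conditions: LiN(SiMe3)2 (1.15 equiv), THF, −78 °C; CO2 (gas); cold aq. HCl to pH 3
Reagents that add atoms: carbon dioxide, O=C=O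
Why: Carboxylation of the lithium ester enolate with CO2 should give the malonic half ester cleanly, since the carboxylate product cannot be carboxylated again.

Step 7
Reactants: 11 4-hydroxy-6-methyl-2H-pyran-2-one (triacetic acid lactone)
Product: 12 4-[(4-methoxyphenyl)methoxy]-6-methyl-2H-pyran-2-one
Conditions: 4-methoxybenzyl alcohol, PPh3, diisopropyl azodicarboxylate, THF, 0 °C to rt
Reagents that add atoms: (4-methoxyphenyl)methanol, COc1ccc(CO)cc1
Why: Mitsunobu alkylation of the acidic enol should place the benzyl group on O4 and avoid the C3 alkylation that benzyl halides and base give.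

Step 8
Reactants: 12 4-[(4-methoxyphenyl)methoxy]-6-methyl-2H-pyran-2-one
Product: 13 2-{4-[(4-methoxyphenyl)methoxy]-2-oxo-2H-pyran-6-yl}acetic acid
Conditions: LiN(iPr)2 (1.1 equiv), THF/DMPU, −78 °C; cannulate into excess CO2 in THF; cold aq. HCl; use without delay
Reagents that add atoms: carbon dioxide, O=C=O
Why: Vinylogous deprotonation of the 6-methyl group should give the extended enolate, which CO2 traps at the methyl carbon (carboxylation of a dienolate at its terminus).

Step 9
Reactants: 13 2-{4-[(4-methoxyphenyl)methoxy]-2-oxo-2H-pyran-6-yl}acetic acid; 10 3-methoxy-3-oxo-2-(CouB)propanoic acid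
Product: 16 methyl 4-{4-[(4-methoxyphenyl)methoxy]-2-oxo-2H-pyran-6-yl}-3-oxo-2-(CouB)butanoate, via acyl imidazolide 14 (not isolated), via acylmalonic half ester 15 (not isolated)
Conditions: 13 (1.5 equiv), 1,1'-carbonyldiimidazole, THF, rt; add to the magnesium salt of 10 [Mg(OEt)2 (0.55 equiv), THF, EtOH stripped]; rt to 40 °C; aq. HCl
Reagents that add atoms: none
Why: In a Masamune–Brooks decarboxylative Claisen condensation the magnesium enolate of the half ester should be C-acylated by the acyl imidazolide under near-neutral conditions that leave the acidic CH2 of 14 alone, and the acylmalonate loses CO2 on acidic work-up.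

Step 10
Reactants: 16 methyl 4-{4-[(4-methoxyphenyl)methoxy]-2-oxo-2H-pyran-6-yl}-3-oxo-2-(CouB)butanoate
Product: 17 methyl 4-(4-hydroxy-2-oxo-2H-pyran-6-yl)-3-oxo-2-(CouB)butanoate (drawn as the keto form; largely enolised)
Conditions: CF3CO2H, anisole (10 equiv), CH2Cl2, 0 °C
Reagents that add atoms: none
Why: Acidolysis of the 4-methoxybenzyl vinylogous ester should free the pyrone OH, the benzyl cation being trapped by anisole (Friedel–Crafts alkylation) while the beta-keto ester, lactones and aryl methyl ethers are acid-stable.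

Step 11
Reactants: 17 methyl 4-(4-hydroxy-2-oxo-2H-pyran-6-yl)-3-oxo-2-(CouB)butanoate
Product: 20 4,5,7-trihydroxy-3-(CouB)-2H-chromen-2-one, via ring-opened triketo diester 18 (not isolated), via acylphloroglucinol keto ester 19 (not isolated)
Conditions: Mg(OCH3)2 (10 equiv), MeOH, reflux, argon; then 2 M HCl, 0 to 50 °C
Reagents that add atoms: none
Why: Methoxide should open the pyrone lactone at its carbonyl to the methyl triketo ester 18, held as a magnesium chelate; the C4a carbanion between the C4 and C5 carbonyls then attacks the new C8a ester in a Claisen condensation, loss of methoxide and enolisation give acylphloroglucinol 19, and a flanking phenoxide (C8a–O) attacks the C2 ester to close the 4-hydroxycoumarin. The closest known reaction is the Mg(OCH3)2 conversion of 6-(2-oxoalkyl)-4-hydroxy-2-pyrones into acylphloroglucinols, followed by the ordinary lactonisation of a 2-hydroxyaryl beta-keto ester. Ring A closes by 6-(enolendo)-exo-trig C-acylation and the half A pyranone by 6-exo-trig O-acylation. No stereocentre is formed, and half B is a flat coumarin whose lactone, if opened by methoxide to the Z-cinnamate, should reclose on acidification. The step needs Claisen folding (C4a onto C8a) in preference to aldol folding (C8 onto C4) and to the other Claisen mode (C6 onto C2). The CouB group on C3 makes the C2–C3–C4 keto ester the most acidic and most hindered part of the chain, so it should sit as a magnesium enolate that is neither an electrophile nor open to retro-Claisen cleavage.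

Step 12
Reactants: 20 4,5,7-trihydroxy-3-(CouB)-2H-chromen-2-one
Product: 21 4,5,7-trimethoxy-3-(CouB)-2H-chromen-2-one
Conditions: (CH3O)2SO2 (6 equiv), K2CO3, acetone, reflux
Reagents that add atoms: dimethyl sulfate, COS(=O)(=O)OC
Why: Williamson O-methylation with a hard electrophile should cap all three hydroxyls, the 4-OH reacting on oxygen as a vinylogous carboxylate (any 2-methoxychromone isomer converges in step 13).

Step 13
Reactants: 21 4,5,7-trimethoxy-3-(CouB)-2H-chromen-2-one
Product: 22 4-hydroxy-5,7-dimethoxy-3-(CouB)-2H-chromen-2-one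
Conditions: LiCl (5 equiv), DMSO, 90 °C; then 1 M HCl
Reagents that add atoms: none
Why: SN2 demethylation by chloride should cleave only the vinylogous methyl ester at O4, whose leaving group is a stabilised coumarin-4-olate, and spare the aryl methyl ethers, as in the LiCl cleavage of methyl tetronates.

Step 14
Reactants: 22 4-hydroxy-5,7-dimethoxy-3-(CouB)-2H-chromen-2-one
Product: 23 5,7-dimethoxy-2-oxo-3-(CouB)-2H-chromen-4-yl trifluoromethanesulfonate
Conditions: (CF3SO2)2O (1.3 equiv), Et3N, CH2Cl2, −78 to 0 °C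
Reagents that add atoms: trifluoromethanesulfonic anhydride, O=S(=O)(OS(=O)(=O)C(F)(F)F)C(F)(F)F
Why: O-sulfonylation of the 4-hydroxycoumarin should give the enol triflate at O4, the usual outcome for 5,7-dimethoxy-4-hydroxycoumarins.

Step 15
Reactants: 23 5,7-dimethoxy-2-oxo-3-(CouB)-2H-chromen-4-yl trifluoromethanesulfonate; 24 (4-methoxyphenyl)boronic acid
Product: 25 5,5',6',7,7',8'-hexamethoxy-4,4'-bis(4-methoxyphenyl)-2H,2'H-[3,3'-bichromene]-2,2'-dione
Conditions: Pd(OAc)2 (5 mol%), SPhos (10 mol%), K3PO4, toluene/H2O (20:1), 80 °C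
Reagents that add atoms: none
Why: Suzuki–Miyaura coupling of the activated vinylogous acyl triflate should succeed with the bulky, electron-rich SPhos ligand, which supports oxidative addition and reductive elimination at the doubly flanked C4.

Step 16
Reactants: 25 5,5',6',7,7',8'-hexamethoxy-4,4'-bis(4-methoxyphenyl)-2H,2'H-[3,3'-bichromene]-2,2'-dione
Product: 27 (3S,3'S,4R,4'R)-5,5',6',7,7',8'-hexamethoxy-4,4'-bis(4-methoxyphenyl)-[3,3'-bichromane]-2,2'-dione, via half-reduced bicoumarin 26 (not isolated)
Conditions: H2 (80 bar), [Ir(cod)((S)-tBu-PHOX)]BArF (5 mol%), CH2Cl2, 50 °C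
Reagents that add atoms: none
Why: Proposed new method: a cationic iridium N,P complex needs no directing group and should add H2 suprafacially to each tetrasubstituted C3=C4 bond, so H3 and H4 come out cis in each half, and if the chiral ligand selects the same face at both alkenes the pseudo-C2 (3S,4R,3'S,4'R) isomer results, helped by the twisted diene, which exposes the face of each coumarin that lies syn to the small C2 carbonyl of the other half; the closest known reactions are Ir–PHOX asymmetric hydrogenation of tetrasubstituted aryl alkenes and the cis hydrogenation of 3,4-disubstituted coumarins and chromenes over palladium.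

Step 17
Reactants: 27 (3S,3'S,4R,4'R)-5,5',6',7,7',8'-hexamethoxy-4,4'-bis(4-methoxyphenyl)-[3,3'-bichromane]-2,2'-dione
Product: 28 (3S,3'S,4R,4'R)-5,5',6',7,7',8'-hexahydroxy-4,4'-bis(4-hydroxyphenyl)-[3,3'-bichromane]-2,2'-dione (CNP0064734.1)
Conditions: BBr3 (20 equiv), CH2Cl2, −78 to 0 °C, argon; MeOH quench at −78 °C; degassed aqueous work-up
Reagents that add atoms: none
Why: Lewis acid cleavage of all eight aryl methyl ethers by BBr3 (O-complexation, then SN2 by bromide) runs without base, so the epimerisable C3 and C3' centres and both lactones should be kept.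

**Compound list**

1 | 3,4,5-trimethoxyphenol | COc1cc(O)cc(OC)c1OC | starting material
2 | 4-methoxybenzoyl chloride | COc1ccc(cc1)C(Cl)=O | starting material
3 | (2-hydroxy-4,5,6-trimethoxyphenyl)(4-methoxyphenyl)methanone | COc1ccc(cc1)C(=O)c1c(O)cc(OC)c(OC)c1OC | intermediate
4 | (3-bromo-2-hydroxy-4,5,6-trimethoxyphenyl)(4-methoxyphenyl)methanone | COc1ccc(cc1)C(=O)c1c(O)c(Br)c(OC)c(OC)c1OC | intermediate
5 | (2-hydroxy-3,4,5,6-tetramethoxyphenyl)(4-methoxyphenyl)methanone | COc1ccc(cc1)C(=O)c1c(O)c(OC)c(OC)c(OC)c1OC | intermediate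
6 | methyl 4-chloro-4-oxobutanoate | COC(=O)CCC(Cl)=O | starting material
7 | methyl 2,3,4,5-tetramethoxy-6-(4-methoxybenzoyl)phenyl butanedioate | COC(=O)CCC(=O)Oc1c(OC)c(OC)c(OC)c(OC)c1C(=O)c1ccc(OC)cc1 | intermediate
8 | 2-[5,6,7,8-tetramethoxy-4-(4-methoxyphenyl)-2-oxo-2H-chromen-3-yl]acetic acid (not isolated) | OC(=O)Cc1c(-c2ccc(OC)cc2)c2c(OC)c(OC)c(OC)c(OC)c2oc1=O | intermediate
9 | methyl 2-[5,6,7,8-tetramethoxy-4-(4-methoxyphenyl)-2-oxo-2H-chromen-3-yl]acetate | COC(=O)Cc1c(-c2ccc(OC)cc2)c2c(OC)c(OC)c(OC)c(OC)c2oc1=O | intermediate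
10 | 3-methoxy-3-oxo-2-(CouB)propanoic acid, racemic | COC(=O)C(C(O)=O)c1c(-c2ccc(OC)cc2)c2c(OC)c(OC)c(OC)c(OC)c2oc1=O | intermediate
11 | 4-hydroxy-6-methyl-2H-pyran-2-one | CC1=CC(O)=CC(=O)O1 | starting material
12 | 4-[(4-methoxyphenyl)methoxy]-6-methyl-2H-pyran-2-one | CC1=CC(OCc2ccc(OC)cc2)=CC(=O)O1 | intermediate
13 | 2-{4-[(4-methoxyphenyl)methoxy]-2-oxo-2H-pyran-6-yl}acetic acid | OC(=O)CC1=CC(OCc2ccc(OC)cc2)=CC(=O)O1 | intermediate
14 | 6-[2-(1H-imidazol-1-yl)-2-oxoethyl]-4-[(4-methoxyphenyl)methoxy]-2H-pyran-2-one (not isolated) | O=C(CC1=CC(OCc2ccc(OC)cc2)=CC(=O)O1)n1ccnc1 | intermediate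
15 | 2-(methoxycarbonyl)-4-{4-[(4-methoxyphenyl)methoxy]-2-oxo-2H-pyran-6-yl}-3-oxo-2-(CouB)butanoic acid (not isolated) | COC(=O)C(C(O)=O)(C(=O)CC1=CC(OCc2ccc(OC)cc2)=CC(=O)O1)c1c(-c2ccc(OC)cc2)c2c(OC)c(OC)c(OC)c(OC)c2oc1=O | intermediate
16 | methyl 4-{4-[(4-methoxyphenyl)methoxy]-2-oxo-2H-pyran-6-yl}-3-oxo-2-(CouB)butanoate | COC(=O)C(C(=O)CC1=CC(OCc2ccc(OC)cc2)=CC(=O)O1)c1c(-c2ccc(OC)cc2)c2c(OC)c(OC)c(OC)c(OC)c2oc1=O | intermediate
17 | methyl 4-(4-hydroxy-2-oxo-2H-pyran-6-yl)-3-oxo-2-(CouB)butanoate (key-step precursor, keto form) | COC(=O)C(C(=O)CC1=CC(O)=CC(=O)O1)c1c(-c2ccc(OC)cc2)c2c(OC)c(OC)c(OC)c(OC)c2oc1=O | intermediate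
18 | dimethyl 3,5,7-trioxo-2-(CouB)nonanedioate (magnesium chelate in the flask, not isolated) | COC(=O)CC(=O)CC(=O)CC(=O)C(C(=O)OC)c1c(-c2ccc(OC)cc2)c2c(OC)c(OC)c(OC)c(OC)c2oc1=O | intermediate
19 | methyl 3-oxo-2-(CouB)-3-(2,4,6-trihydroxyphenyl)propanoate (not isolated) | COC(=O)C(C(=O)c1c(O)cc(O)cc1O)c1c(-c2ccc(OC)cc2)c2c(OC)c(OC)c(OC)c(OC)c2oc1=O | intermediate
20 | 4,5,7-trihydroxy-3-(CouB)-2H-chromen-2-one (key-step product) | O=c1oc2cc(O)cc(O)c2c(O)c1-c1c(-c2ccc(OC)cc2)c2c(OC)c(OC)c(OC)c(OC)c2oc1=O | intermediate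
21 | 4,5,7-trimethoxy-3-(CouB)-2H-chromen-2-one | O=c1oc2cc(OC)cc(OC)c2c(OC)c1-c1c(-c2ccc(OC)cc2)c2c(OC)c(OC)c(OC)c(OC)c2oc1=O | intermediate
22 | 4-hydroxy-5,7-dimethoxy-3-(CouB)-2H-chromen-2-one | O=c1oc2cc(OC)cc(OC)c2c(O)c1-c1c(-c2ccc(OC)cc2)c2c(OC)c(OC)c(OC)c(OC)c2oc1=O | intermediate
23 | 5,7-dimethoxy-2-oxo-3-(CouB)-2H-chromen-4-yl trifluoromethanesulfonate | O=c1oc2cc(OC)cc(OC)c2c(OS(=O)(=O)C(F)(F)F)c1-c1c(-c2ccc(OC)cc2)c2c(OC)c(OC)c(OC)c(OC)c2oc1=O | intermediate
24 | (4-methoxyphenyl)boronic acid | COc1ccc(cc1)B(O)O | starting material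
25 | 5,5',6',7,7',8'-hexamethoxy-4,4'-bis(4-methoxyphenyl)-2H,2'H-[3,3'-bichromene]-2,2'-dione | O=c1oc2cc(OC)cc(OC)c2c(-c2ccc(OC)cc2)c1-c1c(-c2ccc(OC)cc2)c2c(OC)c(OC)c(OC)c(OC)c2oc1=O | intermediate
26 | (3S,4R)-5,7-dimethoxy-4-(4-methoxyphenyl)-3-(CouB)chroman-2-one (drawn with half A reduced first; the isomer reduced first in half B converges; not isolated) | O=C1Oc2cc(OC)cc(OC)c2[C@@H](c2ccc(OC)cc2)[C@H]1c1c(-c2ccc(OC)cc2)c2c(OC)c(OC)c(OC)c(OC)c2oc1=O | intermediate
27 | (3S,3'S,4R,4'R)-5,5',6',7,7',8'-hexamethoxy-4,4'-bis(4-methoxyphenyl)-[3,3'-bichromane]-2,2'-dione | O=C1Oc2cc(OC)cc(OC)c2[C@@H](c2ccc(OC)cc2)[C@H]1[C@H]1C(=O)Oc2c(OC)c(OC)c(OC)c(OC)c2[C@H]1c1ccc(OC)cc1 | intermediate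
28 | (3S,3'S,4R,4'R)-5,5',6',7,7',8'-hexahydroxy-4,4'-bis(4-hydroxyphenyl)-[3,3'-bichromane]-2,2'-dione | O=C1Oc2cc(O)cc(O)c2[C@@H](c2ccc(O)cc2)[C@H]1[C@H]1C(=O)Oc2c(O)c(O)c(O)c(O)c2[C@H]1c1ccc(O)cc1 | target

**Step count**

Total steps: 17. Longest linear sequence: 15 steps (steps 1 to 6 and 9 to 17, from 1 to 28).

**Steps most likely to fail**

Step 16. The two tetrasubstituted, electron-rich C3=C4 bonds may resist homogeneous hydrogenation. The second addition may follow the stereocentres set by the first and not the ligand, which would give the unlike cis,cis isomer. A slowly rotating C3–C3' axis may leave one atropisomer unreactive, and the sense of induction of the ligand is not predictable, so its antipode is the first variable. Fallback (known chemistry), from 25 back to 27: heterogeneous hydrogenation over Pd on carbon (H2 60 bar, EtOAc/AcOH, 60 °C) adds H2 syn to each alkene without absolute control. It should give 27 as the racemate, that is together with the enantiomer of 27 F1, besides the unlike cis,cis diastereomer F2 (racemic). The diastereomers are separated on silica, and 27 is parted from F1 by preparative HPLC on a chiral stationary phase (amylose tris(3,5-dimethylphenylcarbamate)).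

Step 11. The opened chain may fold the wrong way (aldol closure of C8 onto C4 to a resorcylate, or Claisen closure of C6 onto C2), may simply reclose to the pyrone, or the half B lactone may be cleaved by methoxide without reclosing. Fallback, from 8 (isolated from step 5 by acidic aqueous work-up in place of the methanolic HCl) to 22: Friedel–Crafts acylation of 3,5-dimethoxyphenol with acid 8 in BF3·OEt2 at 80 °C should give 1-(2-hydroxy-4,6-dimethoxyphenyl)-2-(CouB)ethan-1-one F3. NaH and diethyl carbonate in toluene at reflux then carbonylate the activated CH2 and lactonise onto the phenol, giving 22 directly. Ring A then comes from a preformed phloroglucinol ether and not from a folded chain.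

Step 9. The magnesium half ester may lose CO2 before it is acylated (returning 9), C-acylation at the crowded carbon next to CouB may be slow, and the acyl imidazolide may enolise and self-condense. Fallback, from 9 and 13 to 16: 13 is converted with 1-chloro-N,N,2-trimethylprop-1-en-1-amine (neutral conditions) into 2-{4-[(4-methoxyphenyl)methoxy]-2-oxo-2H-pyran-6-yl}acetyl chloride F4. This is joined to ester 9 by a titanium-mediated crossed Claisen condensation (TiCl4, Bu3N, N-methylimidazole, CH2Cl2, −45 °C), in which the ester is enolised by soft enolisation and no free malonic acid is involved.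

**Further compounds**

F1 | step 16 | (3R,3'R,4S,4'S)-5,5',6',7,7',8'-hexamethoxy-4,4'-bis(4-methoxyphenyl)-[3,3'-bichromane]-2,2'-dione (enantiomer of 27) | O=C1Oc2cc(OC)cc(OC)c2[C@H](c2ccc(OC)cc2)[C@@H]1[C@@H]1C(=O)Oc2c(OC)c(OC)c(OC)c(OC)c2[C@@H]1c1ccc(OC)cc1
F2 | step 16 | unlike cis,cis diastereomer of 27, racemic, drawn as (3S,4R,3'R,4'S) | O=C1Oc2cc(OC)cc(OC)c2[C@@H](c2ccc(OC)cc2)[C@H]1[C@@H]1C(=O)Oc2c(OC)c(OC)c(OC)c(OC)c2[C@@H]1c1ccc(OC)cc1
F3 | step 11 | 1-(2-hydroxy-4,6-dimethoxyphenyl)-2-(CouB)ethan-1-one | COc1cc(O)c(C(=O)Cc2c(-c3ccc(OC)cc3)c3c(OC)c(OC)c(OC)c(OC)c3oc2=O)c(OC)c1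
F4 | step 9 | 2-{4-[(4-methoxyphenyl)methoxy]-2-oxo-2H-pyran-6-yl}acetyl chloride | O=C(Cl)CC1=CC(OCc2ccc(OC)cc2)=CC(=O)O1
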